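**Retrosynthetic overview**
- Feature: in the dihydrofuran ring (O1–C2–C3–C3a–C7a) both sp3 carbons carry oxygen, so C2–C3 joins two formally electrophilic carbons. C2 also bears the 1-substituted vinyl group CH2=C(CHO)–, whose inner carbon maps onto the central carbon of an allene.
- Key disconnection C2–C3: aryloxyallene plus ortho aldehyde. Copper–boron addition makes the oxygen-bearing allene carbon nucleophilic (2-boryl allylcopper). This closes the dihydrofuran ring, the only ring to be built, onto the purchased benzene ring.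
- The closed transition structure should give the 2,3-cis alcohol, so the 2,3-trans ester is made by inverting C3 with 3-methylbutanoic acid (Mitsunobu).
- The boron on the vinyl carbon is the handle for the aldehyde carbon: B → CH3 (Suzuki–Miyaura) → CH2OH (SeO2) → CHO. The enal is unveiled last, and the C1′ ester is put on after desilylation.
- The allenyl ether aldehyde comes from methyl 5-acetylsalicylate by O-propargylation, asymmetric transfer hydrogenation (sets C1′), silylation, ester reduction, base isomerisation and MnO2 oxidation.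

Key step: step 7

Assumption: the sense of induction of the bisphosphine cannot be predicted for this tethered substrate, so (S,S)-Ph-BPE is written for the 2R,3R series and its mirror image is taken if the first run shows the opposite series; (R)-2-methylbutanoic acid is bought as the single enantiomer.

**Step 1**
Reactants: 1 methyl 5-acetyl-2-hydroxybenzoate; 2 propargyl bromide
Product: 3 methyl 5-acetyl-2-(prop-2-yn-1-yloxy)benzoate
Conditions: K2CO3, DMF, 40 °C
Reagents that add atoms: propargyl bromide (2), C#CCBr
Why: Williamson ether synthesis (SN2 of the phenoxide on the propargylic bromide); the phenol is capped before the ketone is reduced so that no 4-hydroxybenzylic alcohol, which would racemise by way of a para-quinone methide, ever appears.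

**Step 2**
Reactants: 3 methyl 5-acetyl-2-(prop-2-yn-1-yloxy)benzoate
Product: 4 methyl 5-[(1R)-1-hydroxyethyl]-2-(prop-2-yn-1-yloxy)benzoate
Conditions: RuCl(p-cymene)[(R,R)-TsDPEN] (1 mol %), HCO2H–Et3N (5:2), rt
Reagents that add atoms: none
Why: Noyori–Ikariya asymmetric transfer hydrogenation, in which hydride and proton pass to the ketone in an outer-sphere six-membered transition structure ordered by the CH/π contact between the arene ligand and the aryl group, so that the (R,R)-catalyst gives the R carbinol as it does with aryl methyl ketones in general, while ester and alkyne are not reduced.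

**Step 3**
Reactants: 4 methyl 5-[(1R)-1-hydroxyethyl]-2-(prop-2-yn-1-yloxy)benzoate
Product: 5 methyl 5-[(1R)-1-(tert-butyldimethylsilyloxy)ethyl]-2-(prop-2-yn-1-yloxy)benzoate
Conditions: TBSCl, imidazole, DMF, rt
Reagents that add atoms: tert-butyldimethylsilyl chloride, CC(C)(C)[Si](C)(C)Cl
Why: Imidazole-promoted silyl ether formation with retention, since the C–O bond is not touched; the TBS ether withstands hydride, tert-butoxide, the copper and palladium steps and the Mitsunobu reaction.

**Step 4**
Reactants: 5 methyl 5-[(1R)-1-(tert-butyldimethylsilyloxy)ethyl]-2-(prop-2-yn-1-yloxy)benzoate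
Product: 6 {5-[(1R)-1-(tert-butyldimethylsilyloxy)ethyl]-2-(prop-2-yn-1-yloxy)phenyl}methanol
Conditions: i-Bu2AlH (2.5 equiv), CH2Cl2, −78 to 0 °C; aqueous Rochelle salt
Reagents that add atoms: none
Why: Hydride reduction of the benzoate ester to the benzylic alcohol; at low temperature the terminal alkyne is not hydroaluminated and the silyl ether is inert.

**Step 5**
Reactants: 6 {5-[(1R)-1-(tert-butyldimethylsilyloxy)ethyl]-2-(prop-2-yn-1-yloxy)phenyl}methanol
Product: 7 {5-[(1R)-1-(tert-butyldimethylsilyloxy)ethyl]-2-(propa-1,2-dien-1-yloxy)phenyl}methanol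
Conditions: KOt-Bu (2.2 equiv), THF, 0 °C to rt; then H2O
Reagents that add atoms: none
Why: Base-mediated propargyl-to-allenyl ether isomerisation (prototropic shift); the future C3 is kept at the alcohol level because the deprotonated hydroxyl is inert, whereas an ortho aldehyde or ester would be attacked by the propargylic carbanion or by tert-butoxide, and the reaction is stopped before the allene moves on to the 1-propynyl ether.

**Step 6**
Reactants: 7 {5-[(1R)-1-(tert-butyldimethylsilyloxy)ethyl]-2-(propa-1,2-dien-1-yloxy)phenyl}methanol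
Product: 8 5-[(1R)-1-(tert-butyldimethylsilyloxy)ethyl]-2-(propa-1,2-dien-1-yloxy)benzaldehyde
Conditions: activated MnO2 (15 equiv), CH2Cl2, rt
Reagents that add atoms: none
Why: Heterogeneous MnO2 oxidation of a benzylic alcohol, which stops at the aldehyde and is neutral, so that the acid-labile allenyl ether and the silyl ether survive.

**Step 7**
Reactants: 8 5-[(1R)-1-(tert-butyldimethylsilyloxy)ethyl]-2-(propa-1,2-dien-1-yloxy)benzaldehyde; 9 bis(pinacolato)diboron
Product: 12 (2R,3R)-5-[(1R)-1-(tert-butyldimethylsilyloxy)ethyl]-2-[1-(4,4,5,5-tetramethyl-1,3,2-dioxaborolan-2-yl)ethenyl]-2,3-dihydro-1-benzofuran-3-ol (2,3-cis), via Z-allylcopper 10 (not isolated), via O-boryl ether 11 (not isolated)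
Conditions: CuCl (5 mol %), (S,S)-Ph-BPE (6 mol %), NaOt-Bu (20 mol %), B2pin2 (1.2 equiv), THF, 0 °C to rt; pH 7 buffer
Reagents that add atoms: bis(pinacolato)diboron (9), CC1(C)OB(OC1(C)C)B1OC(C)(C)C(C)(C)O1
Why: Proposed new method: LCu–Bpin (monovalent copper, made from CuCl, NaOt-Bu, the bisphosphine and 9) adds syn across the terminal double bond of the aryloxyallene from the side remote from the aryloxy group, with boron on the central carbon, to give the Z-configured 2-boryl allylcopper 10, whose oxygen-bearing γ-carbon attacks the ortho aldehyde through a closed six-membered transition structure; the copper alkoxide is borylated by 9 to 11 with return of LCu–Bpin, and 11 is hydrolysed on work-up. The closest known reaction type is the copper-catalysed enantioselective borylative coupling of monosubstituted allenes with aldehydes and ketones through 2-boryl allylcopper species, which is also known for carbon-tethered allenyl ketones but not for an oxygen-substituted allene tethered to an aldehyde. The dihydrofuran ring closes by 5-exo-trig attack of C2 on the carbonyl carbon C3. C2 and C3 are set in the same event: in the chair open to the Z isomer the ring oxygen on C2 is pseudo-axial and C3a on C3 pseudo-equatorial, the short planar O1–C7a–C3a tether favours this cis-fused bicyclic arrangement, and the borylvinyl group and the hydroxyl should therefore end up cis, as in other allylmetal closures of allenyl aldehydes to five-membered rings, while the chiral bisphosphine selects the aldehyde face and with it the absolute 2R,3R series. The step needs copper–boron addition to the allene and not to the aldehyde, and to the terminal and not the oxygen-bearing double bond: the ortho alkoxy group makes the aldehyde less electrophilic, the C–O σ* orbital lies in the plane of the terminal π bond and activates it, and the tether makes ring closure faster than protonation or E/Z exchange of 10. The remote C1′ centre has no say, so the minor series is a diastereomer, which leaves room for its removal by chromatography or crystallisation.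

**Step 8**
Reactants: 12 (2R,3R)-5-[(1R)-1-(tert-butyldimethylsilyloxy)ethyl]-2-[1-(4,4,5,5-tetramethyl-1,3,2-dioxaborolan-2-yl)ethenyl]-2,3-dihydro-1-benzofuran-3-ol; 13 iodomethane
Product: 14 (2R,3R)-5-[(1R)-1-(tert-butyldimethylsilyloxy)ethyl]-2-(prop-1-en-2-yl)-2,3-dihydro-1-benzofuran-3-ol
Conditions: MeI (3 equiv), Pd2(dba)3 (2.5 mol %), P(o-tol)3 (10 mol %), K2CO3, DMF (trace H2O), 60 °C
Reagents that add atoms: iodomethane (13), CI
Why: Suzuki–Miyaura cross-coupling of an alkenyl pinacol boronate with iodomethane (oxidative addition of MeI to zerovalent palladium, carbonate-assisted transmetalation, reductive elimination); P(o-tol)3 is used because it is not quaternised by MeI as PPh3 would be, a secondary alcohol is not methylated by MeI/K2CO3, and no stereocentre is touched.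

**Step 9**
Reactants: 14 (2R,3R)-5-[(1R)-1-(tert-butyldimethylsilyloxy)ethyl]-2-(prop-1-en-2-yl)-2,3-dihydro-1-benzofuran-3-ol; 15 3-methylbutanoic acid
Product: 16 (2R,3S)-5-[(1R)-1-(tert-butyldimethylsilyloxy)ethyl]-2-(prop-1-en-2-yl)-2,3-dihydro-1-benzofuran-3-yl 3-methylbutanoate
Conditions: PPh3, DIAD, 3-methylbutanoic acid (1.5 equiv each), toluene, 0 °C to rt
Reagents that add atoms: 3-methylbutanoic acid (15), CC(C)CC(=O)O
Why: Mitsunobu esterification, in which the C3 hydroxyl is activated by PPh3/DIAD and displaced by the carboxylate in an SN2 reaction from the opposite face, which in the cis series is the open face anti to the isopropenyl group, so that 3R becomes 3S and the 2,3-trans ester results with C2 untouched; low temperature and the weakly basic carboxylate hold back loss of H-2.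

**Step 10**
Reactants: 16 (2R,3S)-5-[(1R)-1-(tert-butyldimethylsilyloxy)ethyl]-2-(prop-1-en-2-yl)-2,3-dihydro-1-benzofuran-3-yl 3-methylbutanoate
Product: 17 (2R,3S)-5-[(1R)-1-hydroxyethyl]-2-(prop-1-en-2-yl)-2,3-dihydro-1-benzofuran-3-yl 3-methylbutanoate
Conditions: TBAF–AcOH (1:1), THF, 0 °C to rt
Reagents that add atoms: none
Why: Fluoride-induced desilylation; the acetic acid buffer keeps the medium from being basic enough to cleave or eliminate the C3 ester, and the C1′–O bond is not broken, so the R configuration is kept.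

**Step 11**
Reactants: 17 (2R,3S)-5-[(1R)-1-hydroxyethyl]-2-(prop-1-en-2-yl)-2,3-dihydro-1-benzofuran-3-yl 3-methylbutanoate; 18 (2R)-2-methylbutanoic acid
Product: 19 (1R)-1-[(2R,3S)-3-(3-methylbutanoyloxy)-2-(prop-1-en-2-yl)-2,3-dihydro-1-benzofuran-5-yl]ethyl (2R)-2-methylbutanoate
Conditions: DCC, DMAP (10 mol %), CH2Cl2, 0 °C to rt
Reagents that add atoms: (2R)-2-methylbutanoic acid (18), CC[C@@H](C)C(=O)O
Why: Steglich esterification; the alcohol is the nucleophile, so C1′ keeps its configuration, and carbodiimide activation with only catalytic DMAP avoids the ketene pathway by which an acid chloride and an amine base could racemise the α-stereocentre of 18.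

**Step 12**
Reactants: 19 (1R)-1-[(2R,3S)-3-(3-methylbutanoyloxy)-2-(prop-1-en-2-yl)-2,3-dihydro-1-benzofuran-5-yl]ethyl (2R)-2-methylbutanoate
Product: 20 (1R)-1-[(2R,3S)-2-(3-hydroxyprop-1-en-2-yl)-3-(3-methylbutanoyloxy)-2,3-dihydro-1-benzofuran-5-yl]ethyl (2R)-2-methylbutanoate
Conditions: SeO2 (0.5 equiv), t-BuOOH (decane solution, 3 equiv), CH2Cl2, rt
Reagents that add atoms: tert-butyl hydroperoxide, CC(C)(C)OO; selenium dioxide (oxygen carrier), O=[Se]=O
Why: Selenium dioxide allylic oxidation in its tert-butyl hydroperoxide form (ene reaction, then [2,3]-sigmatropic shift), which should take a hydrogen from the methyl group because the only other allylic hydrogen, H-2, sits on a hindered carbon deactivated by the ring oxygen; room temperature spares the C3 ester, and any material oxidised further is already the target.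

**Step 13**
Reactants: 20 (1R)-1-[(2R,3S)-2-(3-hydroxyprop-1-en-2-yl)-3-(3-methylbutanoyloxy)-2,3-dihydro-1-benzofuran-5-yl]ethyl (2R)-2-methylbutanoate
Product: 21 (1R)-1-[(2R,3S)-3-(3-methylbutanoyloxy)-2-(3-oxoprop-1-en-2-yl)-2,3-dihydro-1-benzofuran-5-yl]ethyl (2R)-2-methylbutanoate (target)
Conditions: activated MnO2 (15 equiv), CH2Cl2, rt
Reagents that add atoms: none
Why: MnO2 oxidation of a primary allylic alcohol to the enal under neutral conditions; the aldehyde is unveiled last because a 2-substituted acrolein with an allylic aryloxy group at C2 is open to conjugate addition–elimination by nucleophiles such as DMAP, phosphines or fluoride.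

**Compound list**
1 | methyl 5-acetyl-2-hydroxybenzoate | COC(=O)c1cc(C(C)=O)ccc1O | starting material
2 | propargyl bromide | C#CCBr | starting material
3 | methyl 5-acetyl-2-(prop-2-yn-1-yloxy)benzoate | C#CCOc1ccc(C(C)=O)cc1C(=O)OC | intermediate
4 | methyl 5-[(1R)-1-hydroxyethyl]-2-(prop-2-yn-1-yloxy)benzoate | C#CCOc1ccc([C@@H](C)O)cc1C(=O)OC | intermediate
5 | methyl 5-[(1R)-1-(tert-butyldimethylsilyloxy)ethyl]-2-(prop-2-yn-1-yloxy)benzoate | C#CCOc1ccc([C@@H](C)O[Si](C)(C)C(C)(C)C)cc1C(=O)OC | intermediate
6 | {5-[(1R)-1-(tert-butyldimethylsilyloxy)ethyl]-2-(prop-2-yn-1-yloxy)phenyl}methanol | C#CCOc1ccc([C@@H](C)O[Si](C)(C)C(C)(C)C)cc1CO | intermediate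
7 | {5-[(1R)-1-(tert-butyldimethylsilyloxy)ethyl]-2-(propa-1,2-dien-1-yloxy)phenyl}methanol | C=C=COc1ccc([C@@H](C)O[Si](C)(C)C(C)(C)C)cc1CO | intermediate
8 | 5-[(1R)-1-(tert-butyldimethylsilyloxy)ethyl]-2-(propa-1,2-dien-1-yloxy)benzaldehyde | C=C=COc1ccc([C@@H](C)O[Si](C)(C)C(C)(C)C)cc1C=O | intermediate
9 | bis(pinacolato)diboron | CC1(C)OB(OC1(C)C)B1OC(C)(C)C(C)(C)O1 | starting material
10 | (Z)-2-boryl-3-aryloxyallylcopper, aryl = 2-formyl-4-[(1R)-1-(tert-butyldimethylsilyloxy)ethyl]phenyl (bisphosphine on copper not drawn) | [Cu]C/C(B1OC(C)(C)C(C)(C)O1)=C\Oc1ccc([C@@H](C)O[Si](C)(C)C(C)(C)C)cc1C=O | intermediate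
11 | O-(pinacolatoboryl) ether of 12 (2R,3R) | C=C(B1OC(C)(C)C(C)(C)O1)[C@H]1Oc2ccc([C@@H](C)O[Si](C)(C)C(C)(C)C)cc2[C@H]1OB1OC(C)(C)C(C)(C)O1 | intermediate
12 | (2R,3R)-5-[(1R)-1-(tert-butyldimethylsilyloxy)ethyl]-2-[1-(4,4,5,5-tetramethyl-1,3,2-dioxaborolan-2-yl)ethenyl]-2,3-dihydro-1-benzofuran-3-ol | C=C(B1OC(C)(C)C(C)(C)O1)[C@H]1Oc2ccc([C@@H](C)O[Si](C)(C)C(C)(C)C)cc2[C@H]1O | intermediate
13 | iodomethane | CI | starting material
14 | (2R,3R)-5-[(1R)-1-(tert-butyldimethylsilyloxy)ethyl]-2-(prop-1-en-2-yl)-2,3-dihydro-1-benzofuran-3-ol | C=C(C)[C@H]1Oc2ccc([C@@H](C)O[Si](C)(C)C(C)(C)C)cc2[C@H]1O | intermediate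
15 | 3-methylbutanoic acid | CC(C)CC(=O)O | starting material
16 | (2R,3S)-5-[(1R)-1-(tert-butyldimethylsilyloxy)ethyl]-2-(prop-1-en-2-yl)-2,3-dihydro-1-benzofuran-3-yl 3-methylbutanoate | C=C(C)[C@H]1Oc2ccc([C@@H](C)O[Si](C)(C)C(C)(C)C)cc2[C@@H]1OC(=O)CC(C)C | intermediate
17 | (2R,3S)-5-[(1R)-1-hydroxyethyl]-2-(prop-1-en-2-yl)-2,3-dihydro-1-benzofuran-3-yl 3-methylbutanoate | C=C(C)[C@H]1Oc2ccc([C@@H](C)O)cc2[C@@H]1OC(=O)CC(C)C | intermediate
18 | (2R)-2-methylbutanoic acid | CC[C@@H](C)C(=O)O | starting material
19 | (1R)-1-[(2R,3S)-3-(3-methylbutanoyloxy)-2-(prop-1-en-2-yl)-2,3-dihydro-1-benzofuran-5-yl]ethyl (2R)-2-methylbutanoate | C=C(C)[C@H]1Oc2ccc([C@@H](C)OC(=O)[C@H](C)CC)cc2[C@@H]1OC(=O)CC(C)C | intermediate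
20 | (1R)-1-[(2R,3S)-2-(3-hydroxyprop-1-en-2-yl)-3-(3-methylbutanoyloxy)-2,3-dihydro-1-benzofuran-5-yl]ethyl (2R)-2-methylbutanoate | C=C(CO)[C@H]1Oc2ccc([C@@H](C)OC(=O)[C@H](C)CC)cc2[C@@H]1OC(=O)CC(C)C | intermediate
21 | (1R)-1-[(2R,3S)-3-(3-methylbutanoyloxy)-2-(3-oxoprop-1-en-2-yl)-2,3-dihydro-1-benzofuran-5-yl]ethyl (2R)-2-methylbutanoate | C=C(C=O)[C@H]1Oc2ccc([C@@H](C)OC(=O)[C@H](C)CC)cc2[C@@H]1OC(=O)CC(C)C | target

Total step count: 13. Longest linear sequence: 13 steps (1 to 21).

**Steps most likely to fail**

**Step 7 (new method).** Three things may go wrong: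
- The copper–boron species may add to the aldehyde carbonyl in place of the allene.
- The allylcopper may be protonated before ring closure.
- The ligand may select the aldehyde face only weakly in the tethered transition structure.

The fallback uses known chemistry and closes the ring at O1–C2 instead of C2–C3. It sets out from 8 and comes back at 14. The allenyl ether is hydrolysed (oxalic acid, wet THF, rt) to 5-[(1R)-1-(tert-butyldimethylsilyloxy)ethyl]-2-hydroxybenzaldehyde F1. The phenol is silylated at once (TIPSCl, imidazole, DMF) to the triisopropylsilyl ether aldehyde F2. A Horner–Wadsworth–Emmons reaction with diethyl (2-methylallyl)phosphonate (n-BuLi, THF–DMPU, −78 °C to rt) gives the E-configured 3-methylbuta-1,3-dienyl arene F3. Shi epoxidation (D-fructose-derived ketone, Oxone, K2CO3 buffer, MeCN–dimethoxymethane, 0 °C) attacks the 1,2-disubstituted double bond and leaves the 1,1-disubstituted one, giving the (R,R)-vinyl epoxide F4. The phenol is released (TBAF–AcOH, THF, 0 °C) and Pd(PPh3)4 (5 mol %, THF, rt) is added. Zerovalent palladium ionises the allylic C–O bond with inversion, and the tethered phenol attacks the inner end of the π-allyl unit with a second inversion. The net result is retention at C2, which is the cis alcohol 14.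

**Step 9.** After activation of the C3 hydroxyl, H-2 stands anti to the leaving group in the cis series. Its loss, with aromatisation of the furan ring, or ionisation with leakage of configuration, may outrun capture by the weakly acidic aliphatic acid. Oxidation–reduction at C3 is no way out, since a ketone at C3 would enolise and lose C2.

In the fallback no leaving group is put on C3 at all, and the trans relationship is taken from ring closure with inversion at C2. It sets out from 8, passes through F1 and F2 to the diene F3 as above, and comes back at 16. F3 is epoxidised with the enantiomeric ketone under the same conditions to the (S,S)-vinyl epoxide F5. Unbuffered TBAF (1 equiv, THF, 0 °C to rt) sets the phenoxide free, and it opens the epoxide at the allylic carbon from the rear, as in the known base-induced closure of 2-(oxiran-2-yl)phenolates. This gives the trans alcohol (2R,3S)-5-[(1R)-1-(tert-butyldimethylsilyloxy)ethyl]-2-(prop-1-en-2-yl)-2,3-dihydro-1-benzofuran-3-ol F6. F6 is acylated with retention (3-methylbutanoyl chloride, pyridine, catalytic DMAP, CH2Cl2, 0 °C) to 16.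

**Step 12.** Three things may go wrong:
- The ene reaction may take H-2 instead of a methyl hydrogen.
- Conversion of the 1,1-disubstituted alkene may be sluggish.
- The acidic selenium species may promote loss of the C3 ester.

The fallback replaces the selenium ene/[2,3] sequence by electrophilic chlorination followed by a substitution–oxidation. It sets out from 19 and comes back at 21. Ene-type allylic chlorination with hypochlorous acid made in place (NaOCl, CeCl3·7H2O, CH2Cl2–H2O, 0 °C) gives the 2-(chloromethyl)vinyl compound (1R)-1-[(2R,3S)-2-(3-chloroprop-1-en-2-yl)-3-(3-methylbutanoyloxy)-2,3-dihydro-1-benzofuran-5-yl]ethyl (2R)-2-methylbutanoate F7. Amine N-oxide oxidation of the allylic chloride (N-methylmorpholine N-oxide, MeCN, rt to 40 °C) then gives 21 directly.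

**Further compounds**
F1 | step 7 | 5-[(1R)-1-(tert-butyldimethylsilyloxy)ethyl]-2-hydroxybenzaldehyde | O=Cc1cc([C@@H](C)O[Si](C)(C)C(C)(C)C)ccc1O
F2 | step 7 | 5-[(1R)-1-(tert-butyldimethylsilyloxy)ethyl]-2-(triisopropylsilyloxy)benzaldehyde | O=Cc1cc([C@@H](C)O[Si](C)(C)C(C)(C)C)ccc1O[Si](C(C)C)(C(C)C)C(C)C
F3 | step 7 | tert-butyl(dimethyl){(1R)-1-[3-[(1E)-3-methylbuta-1,3-dien-1-yl]-4-(triisopropylsilyloxy)phenyl]ethoxy}silane | C=C(C)/C=C/c1cc([C@@H](C)O[Si](C)(C)C(C)(C)C)ccc1O[Si](C(C)C)(C(C)C)C(C)C
F4 | step 7 | (2R,3R)-2-{5-[(1R)-1-(tert-butyldimethylsilyloxy)ethyl]-2-(triisopropylsilyloxy)phenyl}-3-(prop-1-en-2-yl)oxirane | C=C(C)[C@H]1O[C@@H]1c1cc([C@@H](C)O[Si](C)(C)C(C)(C)C)ccc1O[Si](C(C)C)(C(C)C)C(C)C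
F5 | step 9 | (2S,3S)-2-{5-[(1R)-1-(tert-butyldimethylsilyloxy)ethyl]-2-(triisopropylsilyloxy)phenyl}-3-(prop-1-en-2-yl)oxirane | C=C(C)[C@@H]1O[C@H]1c1cc([C@@H](C)O[Si](C)(C)C(C)(C)C)ccc1O[Si](C(C)C)(C(C)C)C(C)C
F6 | step 9 | (2R,3S)-5-[(1R)-1-(tert-butyldimethylsilyloxy)ethyl]-2-(prop-1-en-2-yl)-2,3-dihydro-1-benzofuran-3-ol | C=C(C)[C@H]1Oc2ccc([C@@H](C)O[Si](C)(C)C(C)(C)C)cc2[C@@H]1O
F7 | step 12 | (1R)-1-[(2R,3S)-2-(3-chloroprop-1-en-2-yl)-3-(3-methylbutanoyloxy)-2,3-dihydro-1-benzofuran-5-yl]ethyl (2R)-2-methylbutanoate | C=C(CCl)[C@H]1Oc2ccc([C@@H](C)OC(=O)[C@H](C)CC)cc2[C@@H]1OC(=O)CC(C)C
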